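The constants are invented, and the outcome is calculated.

**Reading time.** The time of reading is where you start: 40 min in amber, the same as mean residence time in teal, and 200 min in ochre.

| setting | teal | amber | ochre |
|---|---|---|---|
| substrate | 0.40 M | 0.40 M | 0.40 M |
| remark | one stirred flow tank at steady state, fed with the mixture as stated, mean residence time 40 min | everything together in a closed stirred flask, run for 40 min | one stirred flow tank at steady state, fed with the mixture as stated, mean residence time 200 min |
| time |  | 40 min |  |

- order of the set-ups by the share of target in all that became target or side product or over-reaction product or isomer of the product, at the outlet or at the end, highest first (teal / amber / ochre)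
- share of target in all that became target or side product or over-reaction product or isomer of the product, at the outlet or at the end, teal
- share of target in all that became target or side product or over-reaction product or isomer of the product, at the outlet or at the end, amber
- share of target in all that became target or side product or over-reaction product or isomer of the product, at the outlet or at the end, ochre

- percentages count the substrate that a species holds: one side product counts as two
- the stated concentrations are those of everything mixed, before any reaction; amounts are the same in each set-up
- run time (amber): 40 min

    substrate ⇌ intermediate A (K1 = 0.82, k1 = 2.5 × 10⁻⁴ s⁻¹)
    intermediate A ⇌ intermediate B (K2 = 38, k2 = 2.6 × 10⁻⁴ s⁻¹)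
    intermediate B ⇌ target (K3 = 1.3, k3 = 3.9 × 10⁻⁴ s⁻¹)
    substrate ⇌ target (k4 = 1.3 × 10⁻⁴ s⁻¹)
    substrate + intermediate B → side product (k5 = 3.7 × 10⁻⁴ L mol⁻¹ s⁻¹)
    target → over-reaction product (k6 = 4.2 × 10⁻⁴ s⁻¹)
    target ⇌ isomer of the product (K7 = 0.67, k7 = 7.7 × 10⁻⁴ s⁻¹)

**Exposure number.** Target is lost to over-reaction with rate constant 4.2 × 10⁻⁴ s⁻¹. At 40 min, in teal and amber, you get 1.01: the exposure number N, the over-reaction rate constant times the time in the vessel. For ochre's 200 min, N is 5.04.

**Tank end.** In a steady tank, outflow removes what the step makes, so c(over-reaction product) = N c(target). The isomer balance, with 7.7 × 10⁻⁴ s⁻¹ and 0.67, gives isomer per target of 0.492 in teal and 0.625 in ochre. Side product would lower the share, so leaving it out gives ceilings: 40.0% for teal and 15.0% for ochre.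

**Flask end.** In amber, target starts from nothing. If it rose steadily, over-reaction product per target would be half of N; if it stood level, N itself. Isomer trails target by the isomer equilibrium constant over its forward rate constant, 14.5 min, so I take isomer per target as about 0.427 if target rose steadily and about 0.67 if it stood level. Without side product, the two ends give 51.8% and 37.3%. I commit to the middle, 44.6%, which is higher than teal's ceiling, so amber comes first and ochre last.

**The forecast.** It gives amber > teal > ochre, with 34.9% for teal, 42% for amber and 13.1% for ochre. Its ground is the quick drain of target “The target is drained quickly into the isomer and over-reaction product”. The order is mine too, but its tank values lie below my ceilings, and its amber value lies below my middle.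

**The flask.** The simulation gives amber > teal > ochre: teal 34.9%, amber 41.7%, ochre 13.1%.

**Longer wait.** In amber at 40.0 min, over-reaction product per target reads 0.686, which is 0.681 of N = 1.01. Now take the neighbouring flask, amber left until 2.5 h. There N is 3.78, and the same two ends give shares of 28.6% and 18.3% without side product. The reading of over-reaction product per target is 3.38, which is 0.895 of N. That flask holds 8.48% as side product beside 11.2% as target, and its share of target is 17.2%.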